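**Retrosynthetic overview**
1. The strategy rests on ring B: C8 (CHMe), C9 (quaternary, Me and CH2Ar) and C10 (CH) sit in a row beside the C5=C6 alkene, with the C8 methyl cis to C11 and C11 cis to H10.
2. The arene (C1′–C6′) is attached last at C11 by aryllithium addition to a lactone carbonyl; C8–CH3 and C11H2 come from double deoxygenation; C3′ formylation, O2′ sulfation and debenzylation close the route.
3. The C5=C6 alkene is what remains of a C6 silyl enol ether (enol triflate, then Pd/formate).
4. Ring B is cut at C7–C8 and C9–C10: diene C7=C6(OSi)–C5=C10 on ring A plus the Z-locked C8=C9 of 3-methyl-2(5H)-furanone; a catalytic asymmetric exo [4+2] sets C8, C9 and C10.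
5. Ring order: ring A (bought as 2,2-dimethylcyclohexanone), then ring B with a temporary γ-lactone, then the arene.

Key step: step 4

Numbering: terpenoid numbering (ring A C1–C5, C10; ring B C5–C10; C11 benzylic; arene C1′ on C11, C2′ O-sulfate, C3′ CHO, C4′/C5′ OH). Compounds 7–9 and 16–18 are (8R,9S,10R) and 19–24 are (8R,9R,10S); the spatial arrangement is the same and only CIP priorities change.

Assumption 1: the enantiomer of the oxazaborolidinium ion is chosen so that the C4 Si face of the α-methyl butenolide is shielded; the sense of facial induction has to be confirmed on adduct 7.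
Assumption 2: sulfates 23 and 24 are written in the acid form of the target SMILES but are handled as sodium salts.

**Step 1**
Reactants: 1 2,2-dimethylcyclohexanone
Product: 2 6,6-dimethylcyclohex-1-en-1-yl trifluoromethanesulfonate
Conditions: LDA, THF, −78 °C; PhNTf2, −78 °C → rt
Reagents that add atoms: N-phenylbis(trifluoromethanesulfonimide), O=S(=O)(N(c1ccccc1)S(=O)(=O)C(F)(F)F)C(F)(F)F
Why: Only C6 of the ketone is enolisable, so a single lithium enolate forms and is O-sulfonylated (enol triflate formation).

**Step 2**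
Reactants: 2 6,6-dimethylcyclohex-1-en-1-yl trifluoromethanesulfonate
Product: 4 1-(6,6-dimethylcyclohex-1-en-1-yl)ethan-1-one, via ethoxyvinyl diene 3 (not isolated)
Conditions: Bu3Sn–C(OEt)=CH2, Pd(PPh3)4 (5 mol %), LiCl, THF, reflux; then 1 M HCl, rt
Reagents that add atoms: tributyl(1-ethoxyvinyl)stannane, C=C(OCC)[Sn](CCCC)(CCCC)CCCC; water, O
Why: Stille coupling of an enol triflate with the 1-ethoxyvinyl stannane (chloride-assisted transmetalation) followed by acid hydrolysis of the ethyl enol ether is a standard route to 1-acylcycloalkenes.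

**Step 3**
Reactants: 4 1-(6,6-dimethylcyclohex-1-en-1-yl)ethan-1-one
Product: 5 1-[1-(tert-butyldimethylsilyloxy)vinyl]-6,6-dimethylcyclohex-1-ene
Conditions: TBSOTf, Et3N, CH2Cl2, 0 °C
Reagents that add atoms: tert-butyldimethylsilyl trifluoromethanesulfonate, CC(C)(C)[Si](C)(C)OS(=O)(=O)C(F)(F)F
Why: Soft enolisation of the O-silylated methyl ketone removes a proton from the acetyl CH3 and should give the cross-conjugated 2-silyloxydiene (silyl enol ether formation).

**Step 4**
Reactants: 5 1-[1-(tert-butyldimethylsilyloxy)vinyl]-6,6-dimethylcyclohex-1-ene; 6 3-methyl-2(5H)-furanone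
Product: 7 (8R,9S,10R) tricyclic lactone with C6 silyl enol ether
Conditions: B-(o-tolyl) diphenylprolinol oxazaborolidine (20 mol %; the antipode that gives 7), Tf2NH (17 mol %), CH2Cl2, −40 → 0 °C; Et3N quench
Reagents that add atoms: none
Why: The oxazaborolidinium ion binds the lactone carbonyl of 6 and lowers its LUMO, and diene 5 adds suprafacially across C8=C9 in a concerted, asynchronous [4+2] in which the C7–C8 bond (enol-ether carbon to β-carbon) runs ahead of C9–C10; the closest known reactions are exo-selective Lewis-acid Diels–Alder additions of α-methyl α,β-unsaturated carbonyl compounds to 6,6-dimethyl-1-vinylcyclohexenes and cationic oxazaborolidine catalysis of 2-silyloxydiene additions to unsaturated esters, ketones and quinones, which the butenolide extends. Ring B closes as a cyclohexene by this six-electron cycloaddition and keeps the C5=C6 enol ether. C8 and C9 are set together by the butenolide ring, which holds the OCH2 and the carbonyl cis, so the future C8 methyl and C11 lie on one face. C10 is set by exo approach, in which the catalyst-bound carbonyl points away from the diene and the α-methyl lies under C5, making C11 cis to H10; endo approach would press the Lewis acid complex against the C4 gem-dimethyl group and the silyloxy group. Absolute configuration comes from the catalyst, which must leave the Re face at C4 of 6 open to the diene. Regiochemistry is secured twice, by the silyloxy group (C7 nucleophilic) and by the ring substituent at C10.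

**Step 5**
Reactants: 7 (8R,9S,10R) tricyclic lactone with C6 silyl enol ether
Product: 8 (8R,9S,10R) tricyclic lactone C6 enol triflate
Conditions: CsF, PhNTf2, DME, rt
Reagents that add atoms: N-phenylbis(trifluoromethanesulfonimide), O=S(=O)(N(c1ccccc1)S(=O)(=O)C(F)(F)F)C(F)(F)F
Why: Fluoride cleaves the Si–O bond to a regiodefined caesium enolate that is trapped on oxygen before the double bond can move (direct silyl enol ether to enol triflate exchange), and the lactone has no α-hydrogen.

**Step 6**
Reactants: 8 (8R,9S,10R) tricyclic lactone C6 enol triflate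
Product: 9 (8R,9S,10R) tricyclic lactone with C5=C6 alkene
Conditions: Pd(OAc)2 (5 mol %), PPh3, HCO2H, n-Bu3N, DMF, 60 °C
Reagents that add atoms: none
Why: Oxidative addition of Pd(0) into C6–OTf, formate exchange, decarboxylation to Pd–H and reductive elimination replace OTf by H with the alkene fixed at C5=C6 (formate reduction of an enol triflate).

**Step 7**
Reactants: 10 3,4-bis(benzyloxy)benzaldehyde
Product: 12 3,4-bis(benzyloxy)phenol, via aryl formate 11 (not isolated)
Conditions: mCPBA, CH2Cl2, 0 °C → rt; then K2CO3 (cat.), MeOH, rt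
Reagents that add atoms: 3-chloroperoxybenzoic acid, OOC(=O)c1cccc(Cl)c1
Why: Baeyer–Villiger (Dakin-type) oxidation of the electron-rich benzaldehyde with aryl migration gives the formate, which is methanolysed to the phenol.

**Step 8**
Reactants: 12 3,4-bis(benzyloxy)phenol
Product: 13 4,5-bis(benzyloxy)-2-bromophenol
Conditions: NBS, MeCN, 0 °C
Reagents that add atoms: N-bromosuccinimide, BrN1C(=O)CCC1=O
Why: Electrophilic aromatic bromination should go to C6 of the phenol, the unhindered position ortho to OH and para to the 3-benzyloxy group.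

**Step 9**
Reactants: 13 4,5-bis(benzyloxy)-2-bromophenol
Product: 14 1,2-bis(benzyloxy)-4-bromo-5-(methoxymethoxy)benzene
Conditions: MOMCl, i-Pr2NEt, CH2Cl2, 0 °C → rt
Reagents that add atoms: chloromethyl methyl ether, COCCl
Why: O-alkylation of the phenol gives a MOM ether that tolerates organolithiums, later directs ortho-metalation and is orthogonal to the benzyl ethers.

**Step 10**
Reactants: 14 1,2-bis(benzyloxy)-4-bromo-5-(methoxymethoxy)benzene; 9 (8R,9S,10R) tricyclic lactone with C5=C6 alkene
Product: 16 (8R,9S,10R) C8-hydroxymethyl C11 aryl ketone, via aryllithium 15 (not isolated)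
Conditions: n-BuLi, THF, −78 °C; then 9, −78 → 0 °C; H2O
Reagents that add atoms: none
Why: Bromine–lithium exchange gives the aryllithium, which adds once to the lactone carbonyl (acylation of an organolithium by a lactone); the hemiketal alkoxide persists at low temperature and the ketone, between quaternary C9 and an ortho-substituted arene, is too hindered for a second addition.

**Step 11**
Reactants: 16 (8R,9S,10R) C8-hydroxymethyl C11 aryl ketone
Product: 17 (8R,9S,10R) 1,4-diol (C11 carbinol as epimer mixture)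
Conditions: LiAlH4, THF, 0 °C → rt
Reagents that add atoms: none
Why: Hydride reduction of the aryl ketone (a lactol tautomer reacts through its open form) gives the benzylic alcohol, whose configuration is irrelevant because C11 becomes CH2 in step 13.

**Step 12**
Reactants: 17 (8R,9S,10R) 1,4-diol
Product: 18 (8R,9S,10R) bis(S-methyl xanthate)
Conditions: NaH, imidazole (cat.), THF, 0 °C → rt; CS2; MeI
Reagents that add atoms: carbon disulfide, S=C=S; iodomethane, CI
Why: Both alkoxides add to CS2 and are S-methylated (xanthate formation), and the basic medium avoids closure of the 1,4-diol to a tetrahydrofuran.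

**Step 13**
Reactants: 18 (8R,9S,10R) bis(S-methyl xanthate)
Product: 19 (8R,9R,10S) C8-methyl C11-methylene aryl MOM ether
Conditions: Bu3SnH, ACHN, xylene, 140 °C
Reagents that add atoms: none
Why: Barton–McCombie deoxygenation: stannyl radical adds to each C=S and β-scission releases the benzylic C11 radical easily and the primary radical at the higher temperature, both quenched by Bu3SnH, with no stereocentre involved.

**Step 14**
Reactants: 19 (8R,9R,10S) C8-methyl C11-methylene aryl MOM ether
Product: 21 (8R,9R,10S) C3′ aldehyde MOM ether, via C3′-aryllithium 20 (not isolated)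
Conditions: n-BuLi, TMEDA, THF, −40 → 0 °C; DMF, −78 °C → rt
Reagents that add atoms: N,N-dimethylformamide, CN(C)C=O
Why: Directed ortho-metalation occurs at C3′, the ring position flanked by OMOM and OBn, and the aryllithium is formylated by DMF.

**Step 15**
Reactants: 21 (8R,9R,10S) C3′ aldehyde MOM ether
Product: 22 (8R,9R,10S) C2′ phenol C3′ aldehyde
Conditions: 2 M aq. HCl, THF, 40 °C
Reagents that add atoms: none
Why: Acid hydrolysis of the MOM acetal is assisted by the ortho formyl group and is mild enough to leave the hindered trisubstituted alkene and the benzyl ethers alone.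

**Step 16**
Reactants: 22 (8R,9R,10S) C2′ phenol C3′ aldehyde
Product: 23 (8R,9R,10S) C2′ hydrogen sulfate dibenzyl ether
Conditions: SO3·pyridine, pyridine, 50 °C; Na+ ion-exchange resin
Reagents that add atoms: sulfur trioxide pyridine complex, [O-]S(=O)(=O)[n+]1ccccc1
Why: The only free phenol is O-sulfonated by the SO3 amine complex (aryl sulfate monoester formation).

**Step 17**
Reactants: 23 (8R,9R,10S) C2′ hydrogen sulfate dibenzyl ether
Product: 24 target CNP0115595.2
Conditions: H2 (1 atm), 10 % Pd/C, EtOAc/MeOH, rt, stopped at consumption of 23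
Reagents that add atoms: none
Why: Hydrogenolysis of aryl benzyl ethers should outpace hydrogenation of the hindered C5=C6 alkene next to quaternary C4 and of the chelated, doubly ortho-substituted formyl group, and aryl sulfate salts are inert to H2/Pd.

**Compound list**
1 | 2,2-dimethylcyclohexanone | CC1(C)CCCCC1=O | starting material
2 | 6,6-dimethylcyclohex-1-en-1-yl trifluoromethanesulfonate | CC1(C)CCCC=C1OS(=O)(=O)C(F)(F)F | intermediate
3 | 1-(1-ethoxyvinyl)-6,6-dimethylcyclohex-1-ene | C=C(OCC)C1=CCCCC1(C)C | intermediate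
4 | 1-(6,6-dimethylcyclohex-1-en-1-yl)ethan-1-one | CC(=O)C1=CCCCC1(C)C | intermediate
5 | 1-[1-(tert-butyldimethylsilyloxy)vinyl]-6,6-dimethylcyclohex-1-ene | C=C(O[Si](C)(C)C(C)(C)C)C1=CCCCC1(C)C | intermediate
6 | 3-methyl-2(5H)-furanone | CC1=CCOC1=O | starting material
7 | (3aR,9aR,9bS)-5-(tert-butyldimethylsilyloxy)-6,6,9b-trimethyl-3a,4,6,7,8,9,9a,9b-octahydronaphtho[1,2-c]furan-1(3H)-one; cis-fused lactone, H10 cis to C11 | C1[C@@H]2CC(O[Si](C)(C)C(C)(C)C)=C3[C@@H](CCCC3(C)C)[C@]2(C)C(=O)O1 | intermediate
8 | (3aR,9aR,9bS)-6,6,9b-trimethyl-1-oxo-1,3,3a,4,6,7,8,9,9a,9b-decahydronaphtho[1,2-c]furan-5-yl trifluoromethanesulfonate | C1[C@@H]2CC(OS(=O)(=O)C(F)(F)F)=C3[C@@H](CCCC3(C)C)[C@]2(C)C(=O)O1 | intermediate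
9 | (3aR,9aR,9bS)-6,6,9b-trimethyl-3a,4,6,7,8,9,9a,9b-octahydronaphtho[1,2-c]furan-1(3H)-one | C1[C@@H]2CC=C3[C@@H](CCCC3(C)C)[C@]2(C)C(=O)O1 | intermediate
10 | 3,4-bis(benzyloxy)benzaldehyde | O=Cc1ccc(OCc2ccccc2)c(OCc2ccccc2)c1 | starting material
11 | 3,4-bis(benzyloxy)phenyl formate | O=COc1ccc(OCc2ccccc2)c(OCc2ccccc2)c1 | intermediate
12 | 3,4-bis(benzyloxy)phenol | Oc1ccc(OCc2ccccc2)c(OCc2ccccc2)c1 | intermediate
13 | 4,5-bis(benzyloxy)-2-bromophenol | Oc1cc(OCc2ccccc2)c(OCc2ccccc2)cc1Br | intermediate
14 | 1,2-bis(benzyloxy)-4-bromo-5-(methoxymethoxy)benzene | COCOc1cc(OCc2ccccc2)c(OCc2ccccc2)cc1Br | intermediate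
15 | [4,5-bis(benzyloxy)-2-(methoxymethoxy)phenyl]lithium | COCOc1cc(OCc2ccccc2)c(OCc2ccccc2)cc1[Li] | intermediate
16 | (8R,9S,10R) hydroxy ketone: C8–CH2OH, C9–C(=O)Ar, Ar = 4,5-bis(benzyloxy)-2-(methoxymethoxy)phenyl (in equilibrium with its lactol) | OC[C@@H]1CC=C2[C@@H](CCCC2(C)C)[C@]1(C)C(=O)c1cc(OCc2ccccc2)c(OCc2ccccc2)cc1OCOC | intermediate
17 | (8R,9S,10R) diol: C8–CH2OH, C9–CH(OH)Ar, C11 epimers | OC[C@@H]1CC=C2[C@@H](CCCC2(C)C)[C@]1(C)C(O)c1cc(OCc2ccccc2)c(OCc2ccccc2)cc1OCOC | intermediate
18 | (8R,9S,10R) bis(S-methyl dithiocarbonate) of 17 | CSC(=S)OC[C@@H]1CC=C2[C@@H](CCCC2(C)C)[C@]1(C)C(OC(=S)SC)c1cc(OCc2ccccc2)c(OCc2ccccc2)cc1OCOC | intermediate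
19 | (8R,9R,10S) C8-methyl, C9-CH2Ar, Ar = 4,5-bis(benzyloxy)-2-(methoxymethoxy)phenyl | C[C@@H]1CC=C2[C@@H](CCCC2(C)C)[C@]1(C)Cc1cc(OCc2ccccc2)c(OCc2ccccc2)cc1OCOC | intermediate
20 | C3′-lithio derivative of 19 | C[C@@H]1CC=C2[C@@H](CCCC2(C)C)[C@]1(C)Cc1cc(OCc2ccccc2)c(OCc2ccccc2)c([Li])c1OCOC | intermediate
21 | (8R,9R,10S) 3′-formyl-4′,5′-bis(benzyloxy)-2′-(methoxymethoxy) compound | C[C@@H]1CC=C2[C@@H](CCCC2(C)C)[C@]1(C)Cc1cc(OCc2ccccc2)c(OCc2ccccc2)c(C=O)c1OCOC | intermediate
22 | (8R,9R,10S) 3′-formyl-4′,5′-bis(benzyloxy)-2′-hydroxy compound | C[C@@H]1CC=C2[C@@H](CCCC2(C)C)[C@]1(C)Cc1cc(OCc2ccccc2)c(OCc2ccccc2)c(C=O)c1O | intermediate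
23 | (8R,9R,10S) 3′-formyl-4′,5′-bis(benzyloxy)-2′-yl hydrogen sulfate | C[C@@H]1CC=C2[C@@H](CCCC2(C)C)[C@]1(C)Cc1cc(OCc2ccccc2)c(OCc2ccccc2)c(C=O)c1OS(=O)(=O)O | intermediate
24 | CNP0115595.2, (8R,9R,10S) 3′-formyl-4′,5′-dihydroxy-2′-yl hydrogen sulfate | C[C@@H]1CC=C2[C@@H](CCCC2(C)C)[C@]1(C)Cc1cc(O)c(O)c(C=O)c1OS(=O)(=O)O | target

**Step count**
Total: 17 steps. Longest linear sequence: 14 steps (1, 2, 3, 4, 5, 6, 10, 11, 12, 13, 14, 15, 16, 17); the arene branch is steps 7–9.

**Steps most likely to fail**

Step 4. The α-methyl butenolide is a weak dienophile, so turnover may be slower than acid-induced loss of the silyl enol ether (protodesilylation, or Mukaiyama–Michael addition without ring closure), and exo or facial discrimination may be incomplete. The fallback sets out from triflate 2 and butenolide 6 and comes back at 9. Stille coupling of 2 with tributyl(vinyl)stannane (Pd(PPh3)4, LiCl, THF, reflux) should give 6,6-dimethyl-1-vinylcyclohexene F1, an acid-stable diene of the class known to react exo-selectively with α-methyl unsaturated carbonyl compounds. F1 and 6 under the stronger AlBr3-activated oxazaborolidine of the appropriate handedness (CH2Cl2, −20 °C → rt) should give lactone 9 directly, with regiochemistry resting on the terminal CH2 of the vinyl group as the nucleophilic end; steps 3, 5 and 6 are then not needed.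

Step 13. Fragmentation at the primary xanthate may be slow, returning alcohol or thioformate, and the electron-rich benzylic xanthate may rearrange thermally before reduction. The fallback sets out from hydroxy ketone 16 and comes back at 19, removing the two oxygens one at a time while C11 is still a ketone, so that no oxygen nucleophile can close a tetrahydrofuran. I2, PPh3 and imidazole should give the primary iodide, iodo ketone F2. Bu3SnH/AIBN (toluene, 80 °C) should reduce it to the C8-methyl aryl ketone F3. LiAlH4 then gives the benzylic alcohol F4, NaH/CS2/MeI its xanthate F5, and Bu3SnH/AIBN (toluene, 110 °C) the methylene compound 19.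

Step 17. Hydrogenation of the C5=C6 alkene or reduction of the formyl group may compete with debenzylation. The fallback sets out from 22 and comes back at 24, and avoids hydrogen. BCl3 with pentamethylbenzene (CH2Cl2, −78 °C) should remove both benzyl groups to give the trihydroxy aldehyde F6. t-Bu2Si(OTf)2 and 2,6-lutidine should bridge only the catechol oxygens O4′ and O5′, giving the silylene F7. SO3·pyridine then sulfates the remaining O2′ phenol to the silylene sulfate F8, and buffered fluoride (TBAF/AcOH, THF, 0 °C) releases the catechol to give 24.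

**Further compounds**
F1 | step 4 | 6,6-dimethyl-1-vinylcyclohex-1-ene | C=CC1=CCCCC1(C)C
F2 | step 13 | (8R,9S,10R) C8-iodomethyl C11 aryl ketone | IC[C@@H]1CC=C2[C@@H](CCCC2(C)C)[C@]1(C)C(=O)c1cc(OCc2ccccc2)c(OCc2ccccc2)cc1OCOC
F3 | step 13 | C8-methyl C11 aryl ketone, configuration as in 16 | C[C@@H]1CC=C2[C@@H](CCCC2(C)C)[C@]1(C)C(=O)c1cc(OCc2ccccc2)c(OCc2ccccc2)cc1OCOC
F4 | step 13 | C8-methyl C11 benzylic alcohol, C11 epimers | C[C@@H]1CC=C2[C@@H](CCCC2(C)C)[C@]1(C)C(O)c1cc(OCc2ccccc2)c(OCc2ccccc2)cc1OCOC
F5 | step 13 | S-methyl xanthate of F4 | C[C@@H]1CC=C2[C@@H](CCCC2(C)C)[C@]1(C)C(OC(=S)SC)c1cc(OCc2ccccc2)c(OCc2ccccc2)cc1OCOC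
F6 | step 17 | (8R,9R,10S) 3′-formyl-2′,4′,5′-trihydroxy compound | C[C@@H]1CC=C2[C@@H](CCCC2(C)C)[C@]1(C)Cc1cc(O)c(O)c(C=O)c1O
F7 | step 17 | O4′,O5′-di-tert-butylsilylene derivative of F6 | C[C@@H]1CC=C2[C@@H](CCCC2(C)C)[C@]1(C)Cc1cc2O[Si](C(C)(C)C)(C(C)(C)C)Oc2c(C=O)c1O
F8 | step 17 | O2′ hydrogen sulfate of F7 | C[C@@H]1CC=C2[C@@H](CCCC2(C)C)[C@]1(C)Cc1cc2O[Si](C(C)(C)C)(C(C)(C)C)Oc2c(C=O)c1OS(=O)(=O)O
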